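**Strategy.** Everything rests on closing the α-methylene-γ-butyrolactone (ring O–C6–C7–C11–C12, germacrane numbering) last, by forming the C7–C11 bond inside the finished ten-membered carbocycle. The step exploits the contiguous C6(O)–C7(C)–C8(OH) array, in which C11 and O8 are anti: the carbanion of a C6-O-bound phosphonoacetate (C11) opens a trans-7,8-epoxide at C7 (5-exo, inversion), which sets C7, unveils the unprotected C8 hydroxyl and leaves a phosphonate that formaldehyde turns, in the same flask, into the C11=C13 methylene. The precursor is a protecting-group-free cyclodeca-1(10),4-diene 7,8-epoxide carrying acetate, angelate and phosphonoacetate esters; a titanium–tartrate kinetic resolution sets C6, C7 and C8 together.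

Key step: step 15

Remark: germacrane numbering is used for all ring atoms (C1–C10 in the ten-membered ring, C14 the methyl on C10, C15 the CH2O carbon on C4, C11/C12/C13 the lactone α-carbon, carbonyl and methylene). The target is the (2S,6R,7R,8R) enantiomer with a trans-fused lactone; C4=C5 has C3 and C6 trans (CIP descriptor Z because C15 bears oxygen) and C1=C10 has C2 and C9 cis.

Step 1
Reactants: 1 prop-2-yn-1-ol; 2 methylmagnesium bromide
Product: 4 (2Z)-3-iodo-2-methylprop-2-en-1-ol, via vinylmagnesium chelate 3 (not isolated)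
Conditions: MeMgBr (2.2 equiv), CuI (10 mol %), Et2O–THF, −10 → 23 °C; then I2, −78 → 0 °C
Reagents that add atoms: iodine, [I][I]
Why: Hydroxyl-directed, copper-catalysed anti-carbomagnesiation of the propargylic alkoxide should place the methyl group on the internal carbon and magnesium on the terminal carbon cis to the CH2O arm (chelate 3), so that iodinolysis with retention fixes the Z vinyl iodide, that is the C1=C10 geometry of the target with C9 cis to the future C2.

Step 2
Reactants: 4 (2Z)-3-iodo-2-methylprop-2-en-1-ol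
Product: 5 (1Z)-3-bromo-1-iodo-2-methylprop-1-ene
Conditions: CBr4, PPh3, CH2Cl2, 0 °C
Reagents that add atoms: carbon tetrabromide, BrC(Br)(Br)Br
Why: The Appel reaction should convert the primary allylic alcohol into the bromide under neutral conditions that leave the vinyl iodide and the double-bond geometry untouched.

Step 3
Reactants: 5 (1Z)-3-bromo-1-iodo-2-methylprop-1-ene; 1 prop-2-yn-1-ol
Product: 6 (5Z)-6-iodo-5-methylhex-5-en-2-yn-1-ol
Conditions: CuI (cat.), Bu4NCl (cat.), K2CO3, DMF, 23 °C
Reagents that add atoms: none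
Why: The copper acetylide generated in situ should displace the primary allylic bromide at the unhindered CH2 terminus (SN2, not SN2') to give the skipped enyne, the vinyl iodide being inert towards copper acetylides at room temperature (copper-mediated alkyne–allyl halide coupling).

Step 4
Reactants: 6 (5Z)-6-iodo-5-methylhex-5-en-2-yn-1-ol
Product: 7 (2E,5Z)-6-iodo-5-methylhexa-2,5-dien-1-ol
Conditions: NaAlH2(OCH2CH2OMe)2 (Red-Al), THF, 0 °C
Reagents that add atoms: none
Why: Hydroxyl-directed trans-hydroalumination of the propargylic alcohol and protonolysis should give only the E allylic alcohol (future C7=C8), the vinyl iodide being expected to survive the aluminate at 0 °C.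

Step 5
Reactants: 7 (2E,5Z)-6-iodo-5-methylhexa-2,5-dien-1-ol
Product: 8 (2E,5Z)-6-iodo-5-methylhexa-2,5-dienal
Conditions: MnO2, CH2Cl2, 23 °C
Reagents that add atoms: none
Why: MnO2 should oxidise the allylic alcohol selectively to the E enal under neutral conditions that do not move the skipped C10=C1 double bond into conjugation.

Step 6
Reactants: 1 prop-2-yn-1-ol; 9 allylmagnesium bromide; 8 (2E,5Z)-6-iodo-5-methylhexa-2,5-dienal
Product: 11 rac-(2Z,5E,8Z)-9-iodo-8-methyl-2-(prop-2-en-1-yl)nona-2,5,8-triene-1,4-diol, via allyl-substituted vinylmagnesium chelate 10 (not isolated)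
Conditions: allylMgBr (2.0 equiv), Et2O, 0 °C → reflux; then 8 (0.8 equiv), THF, −78 → 0 °C
Reagents that add atoms: none
Why: Anti-allylmagnesiation of the propargylic alkoxide should give chelate 10, whose alkenyl–magnesium bond adds 1,2 to enal 8 with retention of the alkene geometry (carbomagnesiation of a propargylic alcohol with electrophilic trapping), so that C15 ends cis to C6 and C3 trans to C6 as in the ring-trans C4=C5 bond of the target, while the C6 carbinol forms as a racemate that step 8 resolves.

Step 7
Reactants: 11 racemic diol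
Product: 12 rac-(2Z,5E,8Z)-4-hydroxy-9-iodo-8-methyl-2-(prop-2-en-1-yl)nona-2,5,8-trien-1-yl acetate
Conditions: AcCl (1.05 equiv), 2,4,6-collidine, CH2Cl2, −78 °C
Reagents that add atoms: acetyl chloride, CC(=O)Cl
Why: At −78 °C acetyl chloride with collidine should acylate the unhindered primary allylic hydroxyl much faster than the secondary bis-allylic one, which installs the C15 acetate of the target and stops this hydroxyl from directing the epoxidation.

Step 8
Reactants: 12 racemic monoacetate (only the (4S)-enantiomer is converted)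
Product: 13 (2Z,4R)-4-hydroxy-4-{(2R,3R)-3-[(2Z)-3-iodo-2-methylprop-2-en-1-yl]oxiran-2-yl}-2-(prop-2-en-1-yl)but-2-en-1-yl acetate (6R,7R,8R in germacrane numbering; erythro trans-epoxy alcohol)
Conditions: Ti(OiPr)4 (cat.), D-(−)-diisopropyl tartrate, t-BuOOH (0.55 equiv), 4 Å MS, CH2Cl2, −20 °C
Reagents that add atoms: tert-butyl hydroperoxide, CC(C)(C)OO
Why: Sharpless kinetic resolution: with D-(−)-tartrate the (4S)-enantiomer of 12 should be epoxidised rapidly at the E-disubstituted C7=C8 bond on the face that gives the erythro (anti) epoxy alcohol, which sets C6, C7 and C8 in one catalytic event, whereas the (4R)-enantiomer and the C4=C5 bond (which bears a substituent cis to the carbinol) react slowly, so that the unreacted alcohol is removed by chromatography.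

Step 9
Reactants: 13 epoxy alcohol; 14 2-(diethoxyphosphoryl)acetic acid
Product: 15 (1R,2Z)-4-acetoxy-1-{(2S,3R)-3-[(2Z)-3-iodo-2-methylprop-2-en-1-yl]oxiran-2-yl}-3-(prop-2-en-1-yl)but-2-en-1-yl 2-(diethoxyphosphoryl)acetate (same spatial arrangement as 13; the oxirane descriptor changes only through CIP priorities)
Conditions: DCC, DMAP (cat.), CH2Cl2, 0 → 23 °C
Reagents that add atoms: none
Why: Steglich esterification should acylate the secondary epoxy alcohol under neutral conditions that leave the epoxide, the acetate and the vinyl iodide intact and that do not deprotonate the phosphonoacetate.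

Step 10
Reactants: 15 open-chain phosphonoacetate
Product: 16 (1R,2Z)-4-acetoxy-1-{(2S,3R)-3-[(2Z)-3-iodo-2-methylprop-2-en-1-yl]oxiran-2-yl}-3-(2-oxoethyl)but-2-en-1-yl 2-(diethoxyphosphoryl)acetate (C2 aldehyde)
Conditions: OsO4 (2 mol %), NaIO4, 2,6-lutidine, dioxane–H2O, 23 °C
Reagents that add atoms: osmium tetroxide (catalytic, reoxidised by periodate), O=[Os](=O)(=O)=O; sodium periodate, [Na+].[O-]I(=O)(=O)=O
Why: Lemieux–Johnson cleavage: OsO4 should dihydroxylate the unhindered monosubstituted alkene in preference to the trisubstituted alkenes, which are deactivated by iodine or by two allylic acyloxy groups, and periodate cleaves the diol to the C2 aldehyde, which is used without purification because its double bond is prone to move into conjugation.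

Step 11
Reactants: 16 iodo aldehyde
Product: 17 (6R,7S,8R)-15-acetoxy-7,8-epoxy-2-hydroxy-11,12,13-trinorgermacra-1(10)Z,4Z-dien-6-yl 2-(diethoxyphosphoryl)acetate (ten-membered ring, both C2 epimers)
Conditions: CrCl2 (excess), NiCl2 (cat.), DMSO–THF, 0.002 M, 23 °C
Reagents that add atoms: none
Why: Intramolecular Nozaki–Hiyama–Kishi reaction: the alkenylchromium species formed from the Z vinyl iodide under NiCl2 catalysis should add chemoselectively to the aldehyde under high dilution and close the ten-membered ring with retention of the C1=C10 geometry in the presence of epoxide, esters and phosphonate, the C2 configuration not being controlled here but set in steps 12 and 13.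

Step 12
Reactants: 17 macrocyclic allylic alcohol (C2 epimers)
Product: 18 (6R,7S,8R)-15-acetoxy-7,8-epoxy-2-oxo-11,12,13-trinorgermacra-1(10)Z,4Z-dien-6-yl 2-(diethoxyphosphoryl)acetate
Conditions: Dess–Martin periodinane, CH2Cl2, 0 → 23 °C
Reagents that add atoms: none
Why: Dess–Martin oxidation should convert both C2 epimers into a single Z enone under mild conditions that leave the epoxide and the β,γ-unsaturation untouched.

Step 13
Reactants: 18 macrocyclic enone
Product: 19 (2S,6R,7S,8R)-15-acetoxy-7,8-epoxy-2-hydroxy-11,12,13-trinorgermacra-1(10)Z,4Z-dien-6-yl 2-(diethoxyphosphoryl)acetate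
Conditions: (R)-2-methyl-CBS-oxazaborolidine, catecholborane, toluene, −78 °C
Reagents that add atoms: none
Why: Corey–Bakshi–Shibata reduction: the (R)-oxazaborolidine should bind the ketone with the alkenyl group (C1=C10) as the large and the C3 methylene as the small substituent and deliver hydride to the face that gives the (2S)-allylic alcohol by reagent control, while catecholborane at −78 °C should not touch the epoxide, the esters or the alkenes.

Step 14
Reactants: 19 (2S)-allylic alcohol; 20 angelic acid [(2Z)-2-methylbut-2-enoic acid]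
Product: 21 (2S,6R,7S,8R)-15-acetoxy-2-(angeloyloxy)-7,8-epoxy-11,12,13-trinorgermacra-1(10)Z,4Z-dien-6-yl 2-(diethoxyphosphoryl)acetate
Conditions: 20, 2,4,6-trichlorobenzoyl chloride, Et3N, toluene, 23 °C; then 19, DMAP, toluene, 23 °C
Reagents that add atoms: none
Why: Yamaguchi esterification through the preformed mixed anhydride should acylate the allylic alcohol with retention at C2 under conditions that do not isomerise the angelate to the tiglate and are too weakly basic to trigger the phosphonoacetate.

Step 15
Reactants: 21 epoxy phosphonoacetate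
Product: 23 (2S,6R,7R,8R)-15-acetoxy-2-(angeloyloxy)-8-hydroxygermacra-1(10)Z,4Z,11(13)-trien-12,6-olide (CNP0129394.1), via lithium enolate of phosphono lactone 22 (not isolated)
Conditions: LiN(SiMe3)2 (1.05 equiv), LiCl, THF, −78 → 23 °C; then (CH2O)n, 0 → 23 °C
Reagents that add atoms: formaldehyde (from paraformaldehyde), C=O
Why: Proposed new method: deprotonation of the phosphonoacetate, by far the most acidic C–H bond of 21, gives a lithium phosphonate carbanion whose C11 attacks C7 of the lithium-activated trans-epoxide from the side anti to the C7–O bond; the closest known reaction types are the Stork epoxynitrile cyclization (intramolecular epoxide opening by a stabilised carbanion) and the ester-tethered phosphonoacetate Michael addition/olefination sequence to α-methylene lactones, which has not been shown with an epoxide as the electrophile. The lactone ring closes in the 5-exo-tet mode (the breaking C7–O bond lies outside the new five-membered ring), which should be preferred over 6-endo attack at C8. C7 is the only new stereocenter and is set by SN2 inversion, so that the (6R) ester oxygen and the erythro trans-epoxide translate into the trans ring fusion (H6 and H7 anti) and the anti C11/O8 relationship of the target, while C8 keeps its epoxide oxygen as the free hydroxyl. The C8 alkoxide is quenched internally by the much more acidic α-phosphono lactone C–H, which should suppress Wadsworth–Emmons cyclopropanation and translactonisation and delivers the enolate 22 for the Horner–Wadsworth–Emmons reaction with formaldehyde that installs C13. The step needs chemoselectivity (carbanion formation beside acetate and angelate, secured by the acidity gap and one equivalent of a non-nucleophilic base) and regioselectivity (C7 over C8, secured by ring size), and it requires the ester to reach the s-cis geometry about the C12–O bond inside the macrocycle, which is its main risk.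

**Compound list**

1 | prop-2-yn-1-ol | OCC#C | starting material
2 | methylmagnesium bromide | C[Mg]Br | starting material
3 | 4-methyl-2,5-dihydro-1,2-oxamagnesole (vinylmagnesium chelate) | CC1=C[Mg]OC1 | intermediate (not isolated)
4 | (2Z)-3-iodo-2-methylprop-2-en-1-ol | OC/C(C)=C\I | intermediate
5 | (1Z)-3-bromo-1-iodo-2-methylprop-1-ene | BrC/C(C)=C\I | intermediate
6 | (5Z)-6-iodo-5-methylhex-5-en-2-yn-1-ol | OCC#CC/C(C)=C\I | intermediate
7 | (2E,5Z)-6-iodo-5-methylhexa-2,5-dien-1-ol | OC/C=C/C/C(C)=C\I | intermediate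
8 | (2E,5Z)-6-iodo-5-methylhexa-2,5-dienal | O=C/C=C/C/C(C)=C\I | intermediate
9 | allylmagnesium bromide | C=CC[Mg]Br | starting material
10 | 4-(prop-2-en-1-yl)-2,5-dihydro-1,2-oxamagnesole (vinylmagnesium chelate) | C=CCC1=C[Mg]OC1 | intermediate (not isolated)
11 | rac-(2Z,5E,8Z)-9-iodo-8-methyl-2-(prop-2-en-1-yl)nona-2,5,8-triene-1,4-diol | C=CC/C(CO)=C/C(O)/C=C/C/C(C)=C\I | intermediate
12 | rac-(2Z,5E,8Z)-4-hydroxy-9-iodo-8-methyl-2-(prop-2-en-1-yl)nona-2,5,8-trien-1-yl acetate | C=CC/C(COC(C)=O)=C/C(O)/C=C/C/C(C)=C\I | intermediate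
13 | (2Z,4R)-4-hydroxy-4-{(2R,3R)-3-[(2Z)-3-iodo-2-methylprop-2-en-1-yl]oxiran-2-yl}-2-(prop-2-en-1-yl)but-2-en-1-yl acetate | C=CC/C(COC(C)=O)=C/[C@@H](O)[C@H]1O[C@@H]1C/C(C)=C\I | intermediate
14 | 2-(diethoxyphosphoryl)acetic acid | CCOP(=O)(CC(=O)O)OCC | starting material
15 | (1R,2Z)-4-acetoxy-1-{(2S,3R)-3-[(2Z)-3-iodo-2-methylprop-2-en-1-yl]oxiran-2-yl}-3-(prop-2-en-1-yl)but-2-en-1-yl 2-(diethoxyphosphoryl)acetate | C=CC/C(COC(C)=O)=C/[C@@H](OC(=O)CP(=O)(OCC)OCC)[C@H]1O[C@@H]1C/C(C)=C\I | intermediate
16 | (1R,2Z)-4-acetoxy-1-{(2S,3R)-3-[(2Z)-3-iodo-2-methylprop-2-en-1-yl]oxiran-2-yl}-3-(2-oxoethyl)but-2-en-1-yl 2-(diethoxyphosphoryl)acetate | O=CC/C(COC(C)=O)=C/[C@@H](OC(=O)CP(=O)(OCC)OCC)[C@H]1O[C@@H]1C/C(C)=C\I | intermediate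
17 | (6R,7S,8R)-15-acetoxy-7,8-epoxy-2-hydroxy-11,12,13-trinorgermacra-1(10)Z,4Z-dien-6-yl 2-(diethoxyphosphoryl)acetate, C2 epimers | OC1C/C(COC(C)=O)=C/[C@@H](OC(=O)CP(=O)(OCC)OCC)[C@H]2O[C@@H]2C/C(C)=C\1 | intermediate
18 | (6R,7S,8R)-15-acetoxy-7,8-epoxy-2-oxo-11,12,13-trinorgermacra-1(10)Z,4Z-dien-6-yl 2-(diethoxyphosphoryl)acetate | O=C1C/C(COC(C)=O)=C/[C@@H](OC(=O)CP(=O)(OCC)OCC)[C@H]2O[C@@H]2C/C(C)=C\1 | intermediate
19 | (2S,6R,7S,8R)-15-acetoxy-7,8-epoxy-2-hydroxy-11,12,13-trinorgermacra-1(10)Z,4Z-dien-6-yl 2-(diethoxyphosphoryl)acetate | O[C@H]1C/C(COC(C)=O)=C/[C@@H](OC(=O)CP(=O)(OCC)OCC)[C@H]2O[C@@H]2C/C(C)=C\1 | intermediate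
20 | angelic acid, (2Z)-2-methylbut-2-enoic acid | C/C=C(/C)C(=O)O | starting material
21 | (2S,6R,7S,8R)-15-acetoxy-2-(angeloyloxy)-7,8-epoxy-11,12,13-trinorgermacra-1(10)Z,4Z-dien-6-yl 2-(diethoxyphosphoryl)acetate | C/C=C(/C)C(=O)O[C@H]1C/C(COC(C)=O)=C/[C@@H](OC(=O)CP(=O)(OCC)OCC)[C@H]2O[C@@H]2C/C(C)=C\1 | intermediate
22 | (2S,6R,7R,8R)-15-acetoxy-2-(angeloyloxy)-11-(diethoxyphosphoryl)-8-hydroxy-13-norgermacra-1(10)Z,4Z-dien-12,6-olide, formed as its lithium enolate | C/C=C(/C)C(=O)O[C@H]1C/C(COC(C)=O)=C/[C@H]2OC(=O)C(P(=O)(OCC)OCC)[C@@H]2[C@H](O)C/C(C)=C\1 | intermediate (not isolated)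
23 | (2S,6R,7R,8R)-15-acetoxy-2-(angeloyloxy)-8-hydroxygermacra-1(10)Z,4Z,11(13)-trien-12,6-olide (CNP0129394.1) | C/C=C(/C)C(=O)O[C@H]1C/C(COC(C)=O)=C/[C@H]2OC(=O)C(=C)[C@@H]2[C@H](O)C/C(C)=C\1 | target

**Step count and risks**

Total step count: 15. Longest linear sequence: 15 steps (1 to 23; all other inputs are commercial).

Steps most likely to fail:

Step 15 (labelled step). The carbanion may fail to reach C7 because the ester cannot adopt the s-cis geometry inside the ring, or the base may instead isomerise the epoxide to an allylic alcohol or open it at C8. The fallback closes the same C7–C11 bond in the radical manifold with known chemistry; it sets out from 13 and comes back at 23. O-Propargylation of 13 (propargyl bromide, Ag2O, CH2Cl2) gives the 6-O-propargyl ether of 13 F1. This is taken through the operations of steps 10 to 14: Lemieux–Johnson cleavage to the C2 aldehyde F2, Nozaki–Hiyama–Kishi closure to the ten-membered allylic alcohol F3, Dess–Martin oxidation to the enone F4, CBS reduction to the (2S)-alcohol F5 and Yamaguchi angeloylation to the angelate F6. Cp2TiCl (trivalent titanium, from Cp2TiCl2 and Zn, THF) should then open the epoxide homolytically to the C7 radical, which cyclises 5-exo-dig onto the alkyne and, after hydrogen abstraction, gives the ring-fused 3-methylenetetrahydrofuran with free C8 hydroxyl F7; this is a known route from epoxy propargyl ethers to precursors of α-methylene lactones, and the trans ring fusion is expected. Silylation (Et3SiOTf, 2,6-lutidine) gives the 8-O-triethylsilyl ether F8. Allylic oxidation of the ether methylene C12 (CrO3·3,5-dimethylpyrazole, CH2Cl2, −20 °C) gives the 8-O-triethylsilyl ether of the target F9; the oxidation is placed this late so that no skipped diene is present. HF·pyridine then gives 23.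

Step 11. Oligomerisation may outrun closure of the strained ring that holds the trans-epoxide and the ester, or the β,γ-double bond of the aldehyde may migrate into conjugation before addition. The fallback inverts the order of the two ring closures; it sets out from 15 and comes back at 23. The conditions of step 15, applied to open-chain 15, should give the open-chain α-methylene lactone alcohol F10, and Et3SiOTf/2,6-lutidine gives its triethylsilyl ether F11. Lemieux–Johnson cleavage gives the aldehyde F12, whose Nozaki–Hiyama–Kishi closure now forms the ring system of the natural product itself, without epoxide or phosphonate, as the macrocyclic alcohol F13. Dess–Martin oxidation gives the enone F14, CBS reduction gives the (2S)-alcohol F15, and Yamaguchi angeloylation leads to F9 of the first fallback, which HF·pyridine converts into 23.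

Step 13. Hydride delivery may show poor facial selectivity if the conformation of the macrocyclic Z-enone opposes the oxazaborolidine. The fallback sets out from 18 and comes back at 21. Enone 18 is reduced without a chiral reagent (NaBH4, CeCl3·7H2O, MeOH, −78 °C, Luche reduction) and the epimers are separated. The (2S)-alcohol is 19 and continues with step 14. The (2R)-epimer of 19 F16 is esterified with angelic acid 20 under Mitsunobu conditions (PPh3, DIAD, toluene, 0 °C), which inverts C2 and gives 21.

**Further compounds**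

F1 | step 15 | 6-O-(prop-2-yn-1-yl) ether of 13 | C=CC/C(COC(C)=O)=C/[C@@H](OCC#C)[C@H]1O[C@@H]1C/C(C)=C\I
F2 | step 15 | C2 aldehyde from F1 (terminal vinyl cleaved) | O=CC/C(COC(C)=O)=C/[C@@H](OCC#C)[C@H]1O[C@@H]1C/C(C)=C\I
F3 | step 15 | ten-membered 2-hydroxy 7,8-epoxide with 6-O-propargyl ether, C2 epimers | OC1C/C(COC(C)=O)=C/[C@@H](OCC#C)[C@H]2O[C@@H]2C/C(C)=C\1
F4 | step 15 | corresponding 2-oxo compound (Z enone) | O=C1C/C(COC(C)=O)=C/[C@@H](OCC#C)[C@H]2O[C@@H]2C/C(C)=C\1
F5 | step 15 | corresponding (2S)-alcohol | O[C@H]1C/C(COC(C)=O)=C/[C@@H](OCC#C)[C@H]2O[C@@H]2C/C(C)=C\1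
F6 | step 15 | corresponding (2S)-angelate | C/C=C(/C)C(=O)O[C@H]1C/C(COC(C)=O)=C/[C@@H](OCC#C)[C@H]2O[C@@H]2C/C(C)=C\1
F7 | step 15 | 12-deoxo analogue of 23 (trans-fused 3-methylenetetrahydrofuran O–C12H2–C11(=C13H2)–C7–C6, free 8-OH) | C/C=C(/C)C(=O)O[C@H]1C/C(COC(C)=O)=C/[C@H]2OCC(=C)[C@@H]2[C@H](O)C/C(C)=C\1
F8 | step 15 | 8-O-triethylsilyl ether of F7 | C/C=C(/C)C(=O)O[C@H]1C/C(COC(C)=O)=C/[C@H]2OCC(=C)[C@@H]2[C@H](O[Si](CC)(CC)CC)C/C(C)=C\1
F9 | step 15 | 8-O-triethylsilyl ether of 23 | C/C=C(/C)C(=O)O[C@H]1C/C(COC(C)=O)=C/[C@H]2OC(=O)C(=C)[C@@H]2[C@H](O[Si](CC)(CC)CC)C/C(C)=C\1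
F10 | step 11 | open-chain trans-α-methylene-γ-butyrolactone with free C8 hydroxyl (from 15) | C=CC/C(COC(C)=O)=C/[C@H]1OC(=O)C(=C)[C@@H]1[C@H](O)C/C(C)=C\I
F11 | step 11 | triethylsilyl ether of F10 | C=CC/C(COC(C)=O)=C/[C@H]1OC(=O)C(=C)[C@@H]1[C@H](O[Si](CC)(CC)CC)C/C(C)=C\I
F12 | step 11 | C2 aldehyde from F11 | O=CC/C(COC(C)=O)=C/[C@H]1OC(=O)C(=C)[C@@H]1[C@H](O[Si](CC)(CC)CC)C/C(C)=C\I
F13 | step 11 | ten-membered 2-hydroxy lactone, 8-O-triethylsilyl, C2 epimers | OC1C/C(COC(C)=O)=C/[C@H]2OC(=O)C(=C)[C@@H]2[C@H](O[Si](CC)(CC)CC)C/C(C)=C\1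
F14 | step 11 | corresponding 2-oxo lactone (Z enone) | O=C1C/C(COC(C)=O)=C/[C@H]2OC(=O)C(=C)[C@@H]2[C@H](O[Si](CC)(CC)CC)C/C(C)=C\1
F15 | step 11 | corresponding (2S)-alcohol (de-angeloyl F9) | O[C@H]1C/C(COC(C)=O)=C/[C@H]2OC(=O)C(=C)[C@@H]2[C@H](O[Si](CC)(CC)CC)C/C(C)=C\1
F16 | step 13 | (2R)-epimer of 19 | O[C@@H]1C/C(COC(C)=O)=C/[C@@H](OC(=O)CP(=O)(OCC)OCC)[C@H]2O[C@@H]2C/C(C)=C\1
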